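**Retrosynthetic overview**

- The dihydropyranone ring is closed last: the O1–C2 bond forms by 6-endo oxa-Michael addition of an A-ring ortho-OH onto a free 2-aryl-1-(2,4,6-trihydroxyphenyl)prop-2-en-1-one, and catalyst-controlled protonation at C3 fixes the (R) centre.
- The free enone comes from its tetra-MOM ether by base-free unmasking; the tetra-MOM enone comes from MnO2 oxidation of the allylic alcohol.
- The C3–C4 bond is made from an α-arylvinyllithium (Shapiro reaction of the B-ring methyl ketone trisylhydrazone) and 2,4,6-tris(methoxymethoxy)benzaldehyde.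
- The B-ring chromene comes from chelation-controlled annulation of 2,4-dihydroxyacetophenone with prenal.
- Ring order: the 2,2-dimethylpyran ring first (step 1), the dihydropyranone ring last (step 8); both benzene rings are bought.

Assumption: CIP analysis of the given SMILES gives (3R); the sense of induction of the new catalyst in step 8 cannot be predicted with certainty, so the pseudo-enantiomer that furnishes (3R) in an analytical run is the one used.

**Route**

Step 1
Reactants: 1 1-(2,4-dihydroxyphenyl)ethan-1-one; 2 3-methylbut-2-enal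
Product: 3 1-(5-hydroxy-2,2-dimethyl-2H-chromen-6-yl)ethan-1-one
Conditions: 2 (1.5 equiv), pyridine, 120 °C (sealed tube), 16 h
Reagents that add atoms: none
Why: Chromenylation of a chelated resorcinol: the 2-OH is locked in a hydrogen bond to the acetyl group, so Knoevenagel-type C-alkylation at C3 followed by oxa-6π-electrocyclisation onto the free 4-OH gives the angular 5-hydroxy-6-acetyl chromene.

Step 2
Reactants: 3 1-(5-hydroxy-2,2-dimethyl-2H-chromen-6-yl)ethan-1-one
Product: 4 1-[5-(methoxymethoxy)-2,2-dimethyl-2H-chromen-6-yl]ethan-1-one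
Conditions: NaH (1.2 equiv), MOMCl (1.3 equiv), DMF, 0 °C → rt
Reagents that add atoms: chloromethyl methyl ether (MOMCl), COCCl
Why: Williamson-type O-alkylation (MOM protection) of the sodium phenoxide masks the acidic OH with a group that withstands n-BuLi and MnO2.

Step 3
Reactants: 4 1-[5-(methoxymethoxy)-2,2-dimethyl-2H-chromen-6-yl]ethan-1-one
Product: 5 N'-[(1E)-1-[5-(methoxymethoxy)-2,2-dimethyl-2H-chromen-6-yl]ethylidene]-2,4,6-tri(propan-2-yl)benzenesulfonohydrazide
Conditions: TrisNHNH2 (1.1 equiv), AcOH (cat.), THF, rt → 40 °C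
Reagents that add atoms: 2,4,6-tri(propan-2-yl)benzenesulfonohydrazide, CC(C)c1cc(C(C)C)c(S(=O)(=O)NN)c(C(C)C)c1
Why: Hydrazone formation by condensation of the methyl ketone; the trisyl group is chosen because it fragments cleanly in the Shapiro reaction without competing ortho-lithiation.

Step 4
Reactants: 6 2,4,6-trihydroxybenzaldehyde
Product: 7 2,4,6-tris(methoxymethoxy)benzaldehyde
Conditions: NaH (3.6 equiv), MOMCl (3.9 equiv), DMF, 0 °C → rt
Reagents that add atoms: chloromethyl methyl ether (MOMCl), COCCl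
Why: Exhaustive MOM protection with a hard electrophile gives O- and not C-alkylation of the phloroglucinol ring and removes all acidic protons before the organolithium step.

Step 5
Reactants: 5 N'-[(1E)-1-[5-(methoxymethoxy)-2,2-dimethyl-2H-chromen-6-yl]ethylidene]-2,4,6-tri(propan-2-yl)benzenesulfonohydrazide; 7 2,4,6-tris(methoxymethoxy)benzaldehyde
Product: 9 rac-2-[5-(methoxymethoxy)-2,2-dimethyl-2H-chromen-6-yl]-1-[2,4,6-tris(methoxymethoxy)phenyl]prop-2-en-1-ol, via vinyllithium 8 (not isolated)
Conditions: 5 (1.2 equiv), n-BuLi (2.1 equiv per 5), THF, −78 → 0 °C; then 7 (1.0 equiv), −78 → 0 °C; H2O quench; Et3N-deactivated silica or use crude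
Reagents that add atoms: none
Why: Shapiro reaction then 1,2-addition: n-BuLi removes N–H and the only α-C–H (CH3), warming expels sulfinate and N2 to give the MOM-chelated α-arylvinyllithium, which adds to the non-enolisable aldehyde; the carbinol centre is racemic and is erased in step 6.

Step 6
Reactants: 9 rac-2-[5-(methoxymethoxy)-2,2-dimethyl-2H-chromen-6-yl]-1-[2,4,6-tris(methoxymethoxy)phenyl]prop-2-en-1-ol
Product: 10 2-[5-(methoxymethoxy)-2,2-dimethyl-2H-chromen-6-yl]-1-[2,4,6-tris(methoxymethoxy)phenyl]prop-2-en-1-one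
Conditions: activated MnO2 (15 equiv), CH2Cl2, rt
Reagents that add atoms: none
Why: MnO2 oxidation of an allylic and benzylic alcohol runs under neutral heterogeneous conditions, so the easily ionised carbinol, the chromene and the MOM ethers are not touched.

Step 7
Reactants: 10 2-[5-(methoxymethoxy)-2,2-dimethyl-2H-chromen-6-yl]-1-[2,4,6-tris(methoxymethoxy)phenyl]prop-2-en-1-one
Product: 12 2-(5-hydroxy-2,2-dimethyl-2H-chromen-6-yl)-1-(2,4,6-trihydroxyphenyl)prop-2-en-1-one, via tetrakis(trimethylsilyl) ether 11 (not isolated)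
Conditions: TMSOTf (8 equiv), 2,2'-bipyridyl (12 equiv), CH2Cl2, 0 °C → rt; then H2O, 0 °C; cold extraction, used at once
Reagents that add atoms: none
Why: Silyl triflate/bipyridyl cleavage of aryl MOM ethers turns each ArOMOM into ArOTMS and water then hydrolyses the silyl ethers in a bipyridinium-buffered, base-free medium; the enone has no enolisable hydrogen, and without base the chelated hydroxyaryl enone is expected not to cyclise.

Step 8
Reactants: 12 2-(5-hydroxy-2,2-dimethyl-2H-chromen-6-yl)-1-(2,4,6-trihydroxyphenyl)prop-2-en-1-one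
Product: 14 (3R)-5,7-dihydroxy-3-(5-hydroxy-2,2-dimethyl-2H-chromen-6-yl)-2,3-dihydro-4H-chromen-4-one, via chromen-4-ol enol 13 (not isolated)
Conditions: 9-amino-9-deoxy-epi-quinine or 9-amino-9-deoxy-epi-quinidine 3,5-bis(trifluoromethyl)phenyl squaramide (10 mol %, the pseudo-enantiomer that gives the drawn configuration), CH2Cl2/PhMe 1:1, 4 Å MS, −40 °C; AcOH quench at −40 °C, short SiO2 plug (0.5 % AcOH in eluent)
Reagents that add atoms: none
Why: Proposed new method: an organocatalytic 6-endo-trig oxa-Michael ring closure whose stereocentre is set in the proton transfer that follows C–O bond formation: the quinuclidine nitrogen deprotonates the non-chelated ortho-OH of the A ring, the squaramide N–H pair binds the chelated carbonyl, the phenoxide adds to the terminal CH2 of the α-aryl enone to form O1–C2, and the squaramide-bound enolate (enol 13) is protonated at C3 on one face by the neighbouring quinuclidinium N–H inside the ion pair to give the (3R)-ketone; the two ortho-OH groups are equivalent, so either gives the same product, and at −40 °C the tertiary amine should be too weak to re-enolise the α-aryl ketone, so the kinetic ee should be kept; the closest known reaction types are amine–thiourea-catalysed intramolecular oxa-Michael cyclisations to flavanones and chromanones (stereocentre at the O-bearing carbon) and cinchona-squaramide-catalysed sulfa-Michael/enantioselective protonation of α-substituted enones and acrylates, but an oxa-Michael/asymmetric protonation giving an isoflavanone has not been shown.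

**Compound list**

1 | 1-(2,4-dihydroxyphenyl)ethan-1-one | CC(=O)c1ccc(O)cc1O | starting material
2 | 3-methylbut-2-enal | CC(C)=CC=O | starting material
3 | 1-(5-hydroxy-2,2-dimethyl-2H-chromen-6-yl)ethan-1-one | CC(=O)c1ccc2OC(C)(C)C=Cc2c1O | intermediate
4 | 1-[5-(methoxymethoxy)-2,2-dimethyl-2H-chromen-6-yl]ethan-1-one | CC(=O)c1ccc2OC(C)(C)C=Cc2c1OCOC | intermediate
5 | N'-[(1E)-1-[5-(methoxymethoxy)-2,2-dimethyl-2H-chromen-6-yl]ethylidene]-2,4,6-tri(propan-2-yl)benzenesulfonohydrazide | C/C(=N\NS(=O)(=O)c1c(C(C)C)cc(C(C)C)cc1C(C)C)c1ccc2OC(C)(C)C=Cc2c1OCOC | intermediate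
6 | 2,4,6-trihydroxybenzaldehyde | O=Cc1c(O)cc(O)cc1O | starting material
7 | 2,4,6-tris(methoxymethoxy)benzaldehyde | COCOc1cc(OCOC)c(C=O)c(OCOC)c1 | intermediate
8 | {1-[5-(methoxymethoxy)-2,2-dimethyl-2H-chromen-6-yl]ethenyl}lithium (not isolated) | [Li]C(=C)c1ccc2OC(C)(C)C=Cc2c1OCOC | intermediate
9 | rac-2-[5-(methoxymethoxy)-2,2-dimethyl-2H-chromen-6-yl]-1-[2,4,6-tris(methoxymethoxy)phenyl]prop-2-en-1-ol | C=C(C(O)c1c(OCOC)cc(OCOC)cc1OCOC)c1ccc2OC(C)(C)C=Cc2c1OCOC | intermediate
10 | 2-[5-(methoxymethoxy)-2,2-dimethyl-2H-chromen-6-yl]-1-[2,4,6-tris(methoxymethoxy)phenyl]prop-2-en-1-one | C=C(C(=O)c1c(OCOC)cc(OCOC)cc1OCOC)c1ccc2OC(C)(C)C=Cc2c1OCOC | intermediate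
11 | 2-{2,2-dimethyl-5-[(trimethylsilyl)oxy]-2H-chromen-6-yl}-1-{2,4,6-tris[(trimethylsilyl)oxy]phenyl}prop-2-en-1-one (not isolated) | C=C(C(=O)c1c(O[Si](C)(C)C)cc(O[Si](C)(C)C)cc1O[Si](C)(C)C)c1ccc2OC(C)(C)C=Cc2c1O[Si](C)(C)C | intermediate
12 | 2-(5-hydroxy-2,2-dimethyl-2H-chromen-6-yl)-1-(2,4,6-trihydroxyphenyl)prop-2-en-1-one | C=C(C(=O)c1c(O)cc(O)cc1O)c1ccc2OC(C)(C)C=Cc2c1O | intermediate
13 | 3-(5-hydroxy-2,2-dimethyl-2H-chromen-6-yl)-2H-chromene-4,5,7-triol (catalyst-bound enol, not isolated) | OC1=C(COc2cc(O)cc(O)c12)c1ccc2OC(C)(C)C=Cc2c1O | intermediate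
14 | (3R)-5,7-dihydroxy-3-(5-hydroxy-2,2-dimethyl-2H-chromen-6-yl)-2,3-dihydro-4H-chromen-4-one | CC1(C)C=Cc2c(ccc([C@@H]3COc4cc(O)cc(O)c4C3=O)c2O)O1 | target

**Step count and risks**

Total steps: 8. Longest linear sequence: 7 (steps 1, 2, 3, 5, 6, 7, 8 from compound 1).

Step 8 is the new ring closure. It may give low ee, or the product may racemise on the catalyst. The fallback uses known chemistry, sets out from 12 and comes back at 14. The ring of 12 is closed without induction with NaOAc in EtOH at rt, the established base-mediated cyclisation of 2'-hydroxy-α-methylenedeoxybenzoins, through enol 13. This gives rac-5,7-dihydroxy-3-(5-hydroxy-2,2-dimethyl-2H-chromen-6-yl)-2,3-dihydro-4H-chromen-4-one F1. F1 is resolved by preparative chiral SFC or HPLC on an amylose tris(3,5-dimethylphenylcarbamate) phase with an acidified eluent, and the (3R)-enantiomer is 14. The other fraction, (3S)-5,7-dihydroxy-3-(5-hydroxy-2,2-dimethyl-2H-chromen-6-yl)-2,3-dihydro-4H-chromen-4-one F2, is re-racemised with Et3N and recycled.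

Step 7 is the unmasking to the free enone. The tetraphenol 12 may cyclise to racemate during hydrolysis, or the Lewis acid may damage the enone. The fallback sets out from 10 and comes back at 14. Only one ortho MOM group of the A ring is removed by chelation of boron between that oxygen and the ketone (BCl3 1.05 equiv, CH2Cl2, −78 °C; the two ortho groups are equivalent). This gives 1-[2-hydroxy-4,6-bis(methoxymethoxy)phenyl]-2-[5-(methoxymethoxy)-2,2-dimethyl-2H-chromen-6-yl]prop-2-en-1-one F3, a 2-hydroxyaryl vinyl ketone with a single chelated OH. F3 is cyclised with the catalyst of step 8 (pseudo-enantiomer matched to the required C3 configuration), through 5,7-bis(methoxymethoxy)-3-[5-(methoxymethoxy)-2,2-dimethyl-2H-chromen-6-yl]-2H-chromen-4-ol F4 (not isolated), to (3R)-5,7-bis(methoxymethoxy)-3-[5-(methoxymethoxy)-2,2-dimethyl-2H-chromen-6-yl]-2,3-dihydro-4H-chromen-4-one F5. The three remaining MOM groups are then removed under non-basic heterogeneous conditions (NaHSO4·SiO2, CH2Cl2, rt, ee monitored) to give 14.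

Step 5 is the Shapiro addition. The vinyllithium may be quenched, or may add poorly to the hindered, electron-rich aldehyde. The fallback sets out from 4 and comes back at 9. Ketone 4 is converted with KHMDS and PhNTf2 (THF, −78 °C) into 1-[5-(methoxymethoxy)-2,2-dimethyl-2H-chromen-6-yl]ethenyl trifluoromethanesulfonate F6. F6 is coupled with aldehyde 7 in a Nozaki–Hiyama–Kishi reaction (CrCl2 4 equiv, NiCl2 2 mol %, DMF, rt) through {1-[5-(methoxymethoxy)-2,2-dimethyl-2H-chromen-6-yl]ethenyl}chromium(III) dichloride F7 (not isolated). This gives 9 without any strongly basic organolithium.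

**Further compounds**

F1 | step 8 | rac-5,7-dihydroxy-3-(5-hydroxy-2,2-dimethyl-2H-chromen-6-yl)-2,3-dihydro-4H-chromen-4-one | CC1(C)C=Cc2c(ccc(C3COc4cc(O)cc(O)c4C3=O)c2O)O1
F2 | step 8 | (3S)-5,7-dihydroxy-3-(5-hydroxy-2,2-dimethyl-2H-chromen-6-yl)-2,3-dihydro-4H-chromen-4-one | CC1(C)C=Cc2c(ccc([C@H]3COc4cc(O)cc(O)c4C3=O)c2O)O1
F3 | step 7 | 1-[2-hydroxy-4,6-bis(methoxymethoxy)phenyl]-2-[5-(methoxymethoxy)-2,2-dimethyl-2H-chromen-6-yl]prop-2-en-1-one | C=C(C(=O)c1c(O)cc(OCOC)cc1OCOC)c1ccc2OC(C)(C)C=Cc2c1OCOC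
F4 | step 7 | 5,7-bis(methoxymethoxy)-3-[5-(methoxymethoxy)-2,2-dimethyl-2H-chromen-6-yl]-2H-chromen-4-ol | OC1=C(COc2cc(OCOC)cc(OCOC)c12)c1ccc2OC(C)(C)C=Cc2c1OCOC
F5 | step 7 | (3R)-5,7-bis(methoxymethoxy)-3-[5-(methoxymethoxy)-2,2-dimethyl-2H-chromen-6-yl]-2,3-dihydro-4H-chromen-4-one | CC1(C)C=Cc2c(ccc([C@@H]3COc4cc(OCOC)cc(OCOC)c4C3=O)c2OCOC)O1
F6 | step 5 | 1-[5-(methoxymethoxy)-2,2-dimethyl-2H-chromen-6-yl]ethenyl trifluoromethanesulfonate | C=C(OS(=O)(=O)C(F)(F)F)c1ccc2OC(C)(C)C=Cc2c1OCOC
F7 | step 5 | {1-[5-(methoxymethoxy)-2,2-dimethyl-2H-chromen-6-yl]ethenyl}chromium(III) dichloride | C=C([Cr](Cl)Cl)c1ccc2OC(C)(C)C=Cc2c1OCOC
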